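**Assumption:** CNP0265116.2 is taken exactly as the SMILES given: (3S,6R,7S,8R,9R), 1(10)Z and 4E, in germacrane numbering (C1–C15, lactone C12–O–C6). This numbering is used for all intermediates.

## Retrosynthetic overview

1. Target ⇐ O3-silyl ether; the O8 angelate and O9 acetate are put on an 8,9-diol released from an acetonide after ring formation.
2. The ten-membered carbocycle and the trans γ-lactone form together: C6–C7 bond by a visible-light, chromium-catalysed intramolecular Barbier allylation/lactonization of an E-enal onto a (Z)-2-(bromomethyl)enoate, with C6 and C7 set by C8.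
3. Bromomethyl enoate ⇐ Morita–Baylis–Hillman adduct of the C7 aldehyde; C1=C10 (Z) ⇐ Wittig reaction of an α-alkoxy methyl ketone with a C1–C6 ylide.
4. Ketone half (C7–C10, C14; C8 and C9 bought) ⇐ dimethyl 2,3-O-isopropylidene-D-tartrate. Ylide half (C1–C6, C15; C3 bought) ⇐ (S)-α-hydroxy-γ-butyrolactone (the L-malic acid lactone).
5. Ring order: dioxolane (bought, temporary) → carbocycle and lactone in one step → dioxolane opened.

## Route

Step 1
Reactants: 1 (S)-α-hydroxy-γ-butyrolactone [(3S)-3-hydroxyoxolan-2-one]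
Product: 2 (3S)-3-(tert-butyldiphenylsilyloxy)oxolan-2-one
Conditions: t-BuPh2SiCl, imidazole, DMF, 0 °C → rt
Reagents that add atoms: tert-butyl(chloro)diphenylsilane `CC(C)(C)[Si](Cl)(c1ccccc1)c1ccccc1`
Why: Imidazole-promoted silylation puts on O3 a group that survives base, hydride, the later acetonide hydrolysis and both acylations, and the bought C3 centre is not touched.

Step 2
Reactants: 2 (3S)-3-(tert-butyldiphenylsilyloxy)oxolan-2-one
Product: 3 (3S)-3-(tert-butyldiphenylsilyloxy)-5-hydroxypentan-2-one (in equilibrium with its cyclic hemiketal)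
Conditions: MeLi (1.05 equiv), THF, −78 °C; AcOH quench at −78 °C
Reagents that add atoms: methyllithium `[Li]C`
Why: Mono-addition of an organolithium to a γ-lactone works because the lithium hemiketal is stable at −78 °C, so only one methyl (C15) adds and the cold quench leaves the α-silyloxy centre unepimerized.

Step 3
Reactants: 3 (3S)-3-(tert-butyldiphenylsilyloxy)-5-hydroxypentan-2-one
Product: 4 (3S)-5-chloro-3-(tert-butyldiphenylsilyloxy)pentan-2-one
Conditions: Ph3PCl2, imidazole, CH2Cl2, 0 °C → rt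
Reagents that add atoms: dichlorotriphenylphosphorane `ClP(Cl)(c1ccccc1)(c1ccccc1)c1ccccc1`
Why: Appel-type deoxychlorination of the primary alcohol (open-chain tautomer) gives a chloride that is inert to the phosphonate anion of step 4 but can be displaced later.

Step 4
Reactants: 4 (3S)-5-chloro-3-(tert-butyldiphenylsilyloxy)pentan-2-one
Product: 5 (2E,4S)-6-chloro-4-(tert-butyldiphenylsilyloxy)-N-methoxy-N,3-dimethylhex-2-enamide
Conditions: (EtO)2P(O)CH2C(O)N(OMe)Me, NaH, THF, 0 °C → rt
Reagents that add atoms: diethyl [2-[methoxy(methyl)amino]-2-oxoethyl]phosphonate `CCOP(=O)(CC(=O)N(C)OC)OCC`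
Why: Horner–Wadsworth–Emmons olefination of the activated α-silyloxy methyl ketone places the bulky CH(OSi) branch trans to the amide, giving the 4E alkene with C6 at the Weinreb-amide oxidation level.

Step 5
Reactants: 5 (2E,4S)-6-chloro-4-(tert-butyldiphenylsilyloxy)-N-methoxy-N,3-dimethylhex-2-enamide
Product: 6 [(3S,4E)-3-(tert-butyldiphenylsilyloxy)-6-[methoxy(methyl)amino]-4-methyl-6-oxohex-4-enyl]triphenylphosphonium iodide
Conditions: PPh3, NaI, MeCN, 80 °C
Reagents that add atoms: triphenylphosphine `c1ccc(cc1)P(c1ccccc1)c1ccccc1`; sodium iodide `[Na+].[I-]`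
Why: Finkelstein exchange followed by SN2 quaternization of PPh3 gives the Wittig salt without affecting the enamide or the silyl ether.

Step 6
Reactants: 7 dimethyl (4S,5S)-2,2-dimethyl-1,3-dioxolane-4,5-dicarboxylate (dimethyl 2,3-O-isopropylidene-D-tartrate)
Product: 8 (4S,5S)-N4,N5-dimethoxy-N4,N5,2,2-tetramethyl-1,3-dioxolane-4,5-dicarboxamide
Conditions: MeNH(OMe)·HCl, i-PrMgCl, THF, −20 → 0 °C; aq. NH4Cl
Reagents that add atoms: N,O-dimethylhydroxylamine hydrochloride `CNOC.Cl`
Why: Weinreb amidation of both esters by the magnesium amide proceeds at low temperature, and the trans-dioxolane (C8, C9) is the thermodynamically preferred arrangement so it does not epimerize.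

Step 7
Reactants: 8 (4S,5S)-N4,N5-dimethoxy-N4,N5,2,2-tetramethyl-1,3-dioxolane-4,5-dicarboxamide
Product: 9 (4S,5S)-5-acetyl-N-methoxy-N,2,2-trimethyl-1,3-dioxolane-4-carboxamide
Conditions: MeMgBr (1.3 equiv), THF, −15 → 0 °C; 1 M HCl, 0 °C
Reagents that add atoms: methylmagnesium bromide `C[Mg]Br`
Why: Desymmetrizing Grignard mono-addition to a C2-symmetric bis-Weinreb amide works because the two amides are equivalent and the chelated tetrahedral intermediate of the first addition blocks over-addition and a second attack, giving the C10 methyl ketone (C14 installed).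

Step 8
Reactants: 6 [(3S,4E)-3-(tert-butyldiphenylsilyloxy)-6-[methoxy(methyl)amino]-4-methyl-6-oxohex-4-enyl]triphenylphosphonium iodide; 9 (4S,5S)-5-acetyl-N-methoxy-N,2,2-trimethyl-1,3-dioxolane-4-carboxamide
Product: 11 (4S,5R)-5-[(2Z,5S,6E)-5-(tert-butyldiphenylsilyloxy)-8-[methoxy(methyl)amino]-6-methyl-8-oxoocta-2,6-dien-2-yl]-N-methoxy-N,2,2-trimethyl-1,3-dioxolane-4-carboxamide, via phosphorus ylide 10 (not isolated)
Conditions: 6, KN(SiMe3)2, THF, −78 °C; then 9, −78 → 0 °C
Reagents that add atoms: none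
Why: Wittig olefination of an α-alkoxy methyl ketone with a non-stabilized ylide under salt-free conditions (Sreekumar–Darst–Still selectivity) puts the ylide chain cis to the alkoxy-bearing carbon, giving the 1(10)Z alkene, and the ketone reacts far faster than either Weinreb amide.

Step 9
Reactants: 11 (4S,5R)-5-[(2Z,5S,6E)-5-(tert-butyldiphenylsilyloxy)-8-[methoxy(methyl)amino]-6-methyl-8-oxoocta-2,6-dien-2-yl]-N-methoxy-N,2,2-trimethyl-1,3-dioxolane-4-carboxamide
Product: 12 (4S,5R)-5-[(2Z,5S,6E)-5-(tert-butyldiphenylsilyloxy)-6-methyl-8-oxoocta-2,6-dien-2-yl]-2,2-dimethyl-1,3-dioxolane-4-carbaldehyde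
Conditions: i-Bu2AlH (3 equiv), THF, −78 °C; aq. KNaC4H4O6
Reagents that add atoms: none
Why: Hydride reduction of both Weinreb amides stops at the aldehyde stage because the chelated aluminium hemiaminals collapse only on work-up, giving the C6 E-enal and the C7 α-alkoxy aldehyde in one operation.

Step 10
Reactants: 12 (4S,5R)-5-[(2Z,5S,6E)-5-(tert-butyldiphenylsilyloxy)-6-methyl-8-oxoocta-2,6-dien-2-yl]-2,2-dimethyl-1,3-dioxolane-4-carbaldehyde
Product: 13 methyl 2-[hydroxy[(4R,5R)-5-[(2Z,5S,6E)-5-(tert-butyldiphenylsilyloxy)-6-methyl-8-oxoocta-2,6-dien-2-yl]-2,2-dimethyl-1,3-dioxolan-4-yl]methyl]prop-2-enoate (both C7 carbinol epimers)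
Conditions: methyl acrylate (neat, 10 equiv), 1,4-diazabicyclo[2.2.2]octane (1 equiv), rt, 2–4 d
Reagents that add atoms: methyl acrylate `C=CC(=O)OC`
Why: The Morita–Baylis–Hillman reaction is chemoselective for the highly electrophilic α-alkoxy aldehyde over the hindered β,β-disubstituted enal, the new C7 carbinol centre is removed again in step 11, and the trans-dioxolane keeps C8 from epimerizing.

Step 11
Reactants: 13 methyl 2-[hydroxy[(4R,5R)-5-[(2Z,5S,6E)-5-(tert-butyldiphenylsilyloxy)-6-methyl-8-oxoocta-2,6-dien-2-yl]-2,2-dimethyl-1,3-dioxolan-4-yl]methyl]prop-2-enoate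
Product: 14 methyl (2Z)-2-(bromomethyl)-3-[(4R,5R)-5-[(2Z,5S,6E)-5-(tert-butyldiphenylsilyloxy)-6-methyl-8-oxoocta-2,6-dien-2-yl]-2,2-dimethyl-1,3-dioxolan-4-yl]prop-2-enoate
Conditions: NBS, Me2S, CH2Cl2, −20 °C → rt
Reagents that add atoms: N-bromosuccinimide `BrN1C(=O)CCC1=O`
Why: Corey–Kim-type activation of the Baylis–Hillman alcohol and SN2′ displacement by bromide gives the thermodynamically preferred (Z)-2-(bromomethyl)enoate under neutral conditions that the enal, acetonide and silyl ether tolerate.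

Step 12
Reactants: 14 methyl (2Z)-2-(bromomethyl)-3-[(4R,5R)-5-[(2Z,5S,6E)-5-(tert-butyldiphenylsilyloxy)-6-methyl-8-oxoocta-2,6-dien-2-yl]-2,2-dimethyl-1,3-dioxolan-4-yl]prop-2-enoate
Product: 16 (3S,6R,7S,8R,9R)-3-(tert-butyldiphenylsilyloxy)-8,9-(isopropylidenedioxy)germacra-1(10)Z,4E,11(13)-trien-12,6-olide, via macrocyclic hydroxy ester 15 (not isolated)
Conditions: CrCl2 (20 mol %), 2,4,5,6-tetrakis(carbazol-9-yl)isophthalonitrile (4CzIPN, 2 mol %), diethyl 2,6-dimethyl-1,4-dihydropyridine-3,5-dicarboxylate (Hantzsch ester, 2 equiv), K2HPO4 (2 equiv), degassed DMF/THF (1:1), 450 nm LEDs, 25 °C; 14 added by syringe pump over 20 h (final 3 mM)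
Reagents that add atoms: none
Why: Proposed new method: photoexcited 4CzIPN is reductively quenched by the Hantzsch ester and its radical anion returns trivalent chromium to divalent chromium, which turns the allylic bromide (bromine abstraction, then capture of the allyl radical by a second divalent chromium) into a C13-bound allylchromium whose isomers interconvert and which adds through its γ-carbon C7 to the tethered enal in a chair-like transition state with both ring arms pseudo-equatorial, C6 arriving on the C7 face anti to the C8–O bond of the 1,3-allylic-strain-minimized dioxolane conformer (the face from which the C9 tether delivers it), so that C8 sets C7 (S) and the 6,7-anti alkoxide (C6 R) lactonizes to the trans-lactone and is protonated off chromium to close the cycle; the closest known reactions are the intermolecular photoredox-regenerated chromium or titanium Barbier allylations of aldehydes with allyl bromides and the stoichiometric CrCl2 Nozaki–Hiyama–Kishi macro-allylation used for germacranolide rings, neither of which has been shown as a catalytic, light-driven ten-membered ring closure with in-situ lactonization.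

Step 13
Reactants: 16 (3S,6R,7S,8R,9R)-3-(tert-butyldiphenylsilyloxy)-8,9-(isopropylidenedioxy)germacra-1(10)Z,4E,11(13)-trien-12,6-olide
Product: 17 (3S,6R,7R,8R,9R)-3-(tert-butyldiphenylsilyloxy)-8,9-dihydroxygermacra-1(10)Z,4E,11(13)-trien-12,6-olide
Conditions: AcOH/THF/H2O (3:1:1), 45 °C
Reagents that add atoms: none
Why: Acid-catalysed acetal hydrolysis cleaves the strained trans-fused dioxolane under conditions that leave the tert-butyldiphenylsilyl ether, the lactone and the oxygen-flanked (deactivated) ring alkenes intact.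

Step 14
Reactants: 17 (3S,6R,7R,8R,9R)-3-(tert-butyldiphenylsilyloxy)-8,9-dihydroxygermacra-1(10)Z,4E,11(13)-trien-12,6-olide
Product: 18 (3S,6R,7R,8R,9R)-9-acetoxy-3-(tert-butyldiphenylsilyloxy)-8-hydroxygermacra-1(10)Z,4E,11(13)-trien-12,6-olide
Conditions: AcCl (1.1 equiv), 2,4,6-collidine, CH2Cl2, −40 → −20 °C
Reagents that add atoms: acetyl chloride `CC(=O)Cl`
Why: Sterically governed low-temperature acylation should acetylate O9–H selectively, because it is flanked by the planar sp2 carbon C10 whereas O8–H sits next to the ring-fusion methine C7 and is hydrogen-bonded to the lactone carbonyl.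

Step 15
Reactants: 18 (3S,6R,7R,8R,9R)-9-acetoxy-3-(tert-butyldiphenylsilyloxy)-8-hydroxygermacra-1(10)Z,4E,11(13)-trien-12,6-olide
Product: 19 (3S,6R,7S,8R,9R)-9-acetoxy-8-angeloyloxy-3-(tert-butyldiphenylsilyloxy)germacra-1(10)Z,4E,11(13)-trien-12,6-olide
Conditions: angelic acid, 2,4,6-trichlorobenzoyl chloride, Et3N, toluene, rt; then 18, 65 °C
Reagents that add atoms: angelic acid `C/C=C(/C)C(=O)O`
Why: Yamaguchi-type mixed-anhydride esterification without a nucleophilic catalyst is the standard way to acylate a hindered secondary alcohol with angelic acid without isomerization to the tiglate.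

Step 16
Reactants: 19 (3S,6R,7S,8R,9R)-9-acetoxy-8-angeloyloxy-3-(tert-butyldiphenylsilyloxy)germacra-1(10)Z,4E,11(13)-trien-12,6-olide
Product: 20 CNP0265116.2, (3S,6R,7S,8R,9R)-9-acetoxy-8-angeloyloxy-3-hydroxygermacra-1(10)Z,4E,11(13)-trien-12,6-olide
Conditions: HF·pyridine, pyridine, THF, 0 °C → rt
Reagents that add atoms: none
Why: Fluoride-mediated Si–O cleavage under buffered, mildly acidic conditions removes the silyl ether while sparing the acetate, the angelate and the α-methylene lactone.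

## Compound list

1 | (S)-α-hydroxy-γ-butyrolactone, (3S)-3-hydroxyoxolan-2-one | `O=C1[C@@H](O)CCO1` | starting material
2 | (3S)-3-(tert-butyldiphenylsilyloxy)oxolan-2-one | `O=C1[C@@H](O[Si](c2ccccc2)(c2ccccc2)C(C)(C)C)CCO1` | intermediate
3 | (3S)-3-(tert-butyldiphenylsilyloxy)-5-hydroxypentan-2-one | `CC(=O)[C@@H](O[Si](c1ccccc1)(c1ccccc1)C(C)(C)C)CCO` | intermediate
4 | (3S)-5-chloro-3-(tert-butyldiphenylsilyloxy)pentan-2-one | `CC(=O)[C@@H](O[Si](c1ccccc1)(c1ccccc1)C(C)(C)C)CCCl` | intermediate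
5 | (2E,4S)-6-chloro-4-(tert-butyldiphenylsilyloxy)-N-methoxy-N,3-dimethylhex-2-enamide | `CON(C)C(=O)/C=C(\C)[C@@H](O[Si](c1ccccc1)(c1ccccc1)C(C)(C)C)CCCl` | intermediate
6 | [(3S,4E)-3-(tert-butyldiphenylsilyloxy)-6-[methoxy(methyl)amino]-4-methyl-6-oxohex-4-enyl]triphenylphosphonium iodide | `CON(C)C(=O)/C=C(\C)[C@@H](O[Si](c1ccccc1)(c1ccccc1)C(C)(C)C)CC[P+](c1ccccc1)(c1ccccc1)c1ccccc1.[I-]` | intermediate
7 | dimethyl (4S,5S)-2,2-dimethyl-1,3-dioxolane-4,5-dicarboxylate (dimethyl 2,3-O-isopropylidene-D-tartrate) | `COC(=O)[C@H]1OC(C)(C)O[C@@H]1C(=O)OC` | starting material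
8 | (4S,5S)-N4,N5-dimethoxy-N4,N5,2,2-tetramethyl-1,3-dioxolane-4,5-dicarboxamide | `CON(C)C(=O)[C@H]1OC(C)(C)O[C@@H]1C(=O)N(C)OC` | intermediate
9 | (4S,5S)-5-acetyl-N-methoxy-N,2,2-trimethyl-1,3-dioxolane-4-carboxamide | `CC(=O)[C@H]1OC(C)(C)O[C@@H]1C(=O)N(C)OC` | intermediate
10 | phosphorus ylide of 6, (2E,4S)-4-(tert-butyldiphenylsilyloxy)-N-methoxy-N,3-dimethyl-6-(triphenylphosphoranylidene)hex-2-enamide | `CON(C)C(=O)/C=C(\C)[C@@H](O[Si](c1ccccc1)(c1ccccc1)C(C)(C)C)CC=P(c1ccccc1)(c1ccccc1)c1ccccc1` | intermediate (not isolated)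
11 | (4S,5R)-5-[(2Z,5S,6E)-5-(tert-butyldiphenylsilyloxy)-8-[methoxy(methyl)amino]-6-methyl-8-oxoocta-2,6-dien-2-yl]-N-methoxy-N,2,2-trimethyl-1,3-dioxolane-4-carboxamide | `CON(C)C(=O)/C=C(\C)[C@@H](O[Si](c1ccccc1)(c1ccccc1)C(C)(C)C)C/C=C(/C)[C@H]1OC(C)(C)O[C@@H]1C(=O)N(C)OC` | intermediate
12 | (4S,5R)-5-[(2Z,5S,6E)-5-(tert-butyldiphenylsilyloxy)-6-methyl-8-oxoocta-2,6-dien-2-yl]-2,2-dimethyl-1,3-dioxolane-4-carbaldehyde | `O=C/C=C(\C)[C@@H](O[Si](c1ccccc1)(c1ccccc1)C(C)(C)C)C/C=C(/C)[C@H]1OC(C)(C)O[C@@H]1C=O` | intermediate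
13 | methyl 2-[hydroxy[(4R,5R)-5-[(2Z,5S,6E)-5-(tert-butyldiphenylsilyloxy)-6-methyl-8-oxoocta-2,6-dien-2-yl]-2,2-dimethyl-1,3-dioxolan-4-yl]methyl]prop-2-enoate, mixture of C7 epimers | `O=C/C=C(\C)[C@@H](O[Si](c1ccccc1)(c1ccccc1)C(C)(C)C)C/C=C(/C)[C@H]1OC(C)(C)O[C@@H]1C(O)C(=C)C(=O)OC` | intermediate
14 | methyl (2Z)-2-(bromomethyl)-3-[(4R,5R)-5-[(2Z,5S,6E)-5-(tert-butyldiphenylsilyloxy)-6-methyl-8-oxoocta-2,6-dien-2-yl]-2,2-dimethyl-1,3-dioxolan-4-yl]prop-2-enoate | `O=C/C=C(\C)[C@@H](O[Si](c1ccccc1)(c1ccccc1)C(C)(C)C)C/C=C(/C)[C@H]1OC(C)(C)O[C@@H]1/C=C(\CBr)C(=O)OC` | intermediate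
15 | methyl (3S,6R,7S,8R,9R)-3-(tert-butyldiphenylsilyloxy)-6-hydroxy-8,9-(isopropylidenedioxy)germacra-1(10)Z,4E,11(13)-trien-12-oate | `C=C(C(=O)OC)[C@H]1[C@H](O)/C=C(\C)[C@@H](O[Si](c2ccccc2)(c2ccccc2)C(C)(C)C)C/C=C(/C)[C@H]2OC(C)(C)O[C@@H]21` | intermediate (not isolated)
16 | (3S,6R,7S,8R,9R)-3-(tert-butyldiphenylsilyloxy)-8,9-(isopropylidenedioxy)germacra-1(10)Z,4E,11(13)-trien-12,6-olide | `C=C1C(=O)O[C@@H]2/C=C(\C)[C@@H](O[Si](c3ccccc3)(c3ccccc3)C(C)(C)C)C/C=C(/C)[C@H]3OC(C)(C)O[C@@H]3[C@@H]12` | intermediate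
17 | (3S,6R,7R,8R,9R)-3-(tert-butyldiphenylsilyloxy)-8,9-dihydroxygermacra-1(10)Z,4E,11(13)-trien-12,6-olide | `C=C1C(=O)O[C@@H]2/C=C(\C)[C@@H](O[Si](c3ccccc3)(c3ccccc3)C(C)(C)C)C/C=C(/C)[C@@H](O)[C@H](O)[C@@H]12` | intermediate
18 | (3S,6R,7R,8R,9R)-9-acetoxy-3-(tert-butyldiphenylsilyloxy)-8-hydroxygermacra-1(10)Z,4E,11(13)-trien-12,6-olide | `C=C1C(=O)O[C@@H]2/C=C(\C)[C@@H](O[Si](c3ccccc3)(c3ccccc3)C(C)(C)C)C/C=C(/C)[C@@H](OC(C)=O)[C@H](O)[C@@H]12` | intermediate
19 | (3S,6R,7S,8R,9R)-9-acetoxy-8-angeloyloxy-3-(tert-butyldiphenylsilyloxy)germacra-1(10)Z,4E,11(13)-trien-12,6-olide | `C=C1C(=O)O[C@@H]2/C=C(\C)[C@@H](O[Si](c3ccccc3)(c3ccccc3)C(C)(C)C)C/C=C(/C)[C@@H](OC(C)=O)[C@H](OC(=O)/C(C)=C\C)[C@@H]12` | intermediate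
20 | CNP0265116.2, (3S,6R,7S,8R,9R)-9-acetoxy-8-angeloyloxy-3-hydroxygermacra-1(10)Z,4E,11(13)-trien-12,6-olide | `C=C1C(=O)O[C@@H]2/C=C(\C)[C@@H](O)C/C=C(/C)[C@@H](OC(C)=O)[C@H](OC(=O)/C(C)=C\C)[C@@H]12` | target

## Step count and risk

Total step count: 16 (steps 1–5 for the ylide half, steps 6–7 for the ketone half, steps 8–16 after coupling).
Longest linear sequence: 14 steps (steps 1–5, then 8–16).

The three steps most likely to fail:

Step 12 (the new light-driven macro-allylation). Risks are reduction or 1,4-elimination of the allyl intermediate, the wrong C6/C7 diastereomer, and oligomers. The fallback uses known chemistry, sets out from 14 and comes back at 16. It is the stoichiometric, thermal Nozaki–Hiyama–Kishi macro-allylation (CrCl2, 8 equiv, THF/DMF, 3 mM, 25 → 50 °C, no light and no photocatalyst), the established way to close germacranolide rings. The hydroxy ester 15 is isolated and lactonized in a separate operation (pyridinium p-toluenesulfonate, CH2Cl2, 40 °C). This replaces the light-driven catalytic cycle by stoichiometric two-electron organochromium chemistry and separates C–C bond formation from lactonization. It needs no compound outside the list (none F0).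

Step 14 (regioselective acetylation of the 8,9-diol). The steric argument for O9 is a prediction, not a precedent. The fallback sets out from 17 and comes back at 19, reversing the order of the two acylations so that the bulky acyl donor makes the choice. The mixed anhydride of angelic acid and 2,4,6-trichlorobenzoyl chloride (Et3N, toluene, 25 °C) gives the 8-O-angeloyl 9-alcohol F1 if O8–H proves to be the more reactive hydroxyl. Ac2O/pyridine then acetylates O9 to give 19, bypassing 18.

Step 15 (angeloylation of the hindered O8–H next to an acetate). Risks are tiglate formation, acetyl migration from O9, and relactonization towards O8 under base and heat. The fallback sets out from 18 and comes back at 19 by building the angelate on the molecule. O8–H is esterified with 2-[bis(2,2,2-trifluoroethoxy)phosphoryl]propanoic acid (EDC·HCl, catalytic 4-(dimethylamino)pyridine, CH2Cl2, 0 °C), an unhindered saturated acid that cannot isomerize, to give the phosphonopropionate ester F2. Still–Gennari olefination with acetaldehyde (KN(SiMe3)2, 18-crown-6, THF, −78 °C) is Z-selective and so delivers the angelate 19.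

## Further compounds

F0 | step 12 | none | none
F1 | step 14 | (3S,6R,7S,8R,9R)-8-angeloyloxy-3-(tert-butyldiphenylsilyloxy)-9-hydroxygermacra-1(10)Z,4E,11(13)-trien-12,6-olide | `C=C1C(=O)O[C@@H]2/C=C(\C)[C@@H](O[Si](c3ccccc3)(c3ccccc3)C(C)(C)C)C/C=C(/C)[C@@H](O)[C@H](OC(=O)/C(C)=C\C)[C@@H]12`
F2 | step 15 | (3S,6R,7S,8R,9R)-9-acetoxy-8-[2-[bis(2,2,2-trifluoroethoxy)phosphoryl]propanoyloxy]-3-(tert-butyldiphenylsilyloxy)germacra-1(10)Z,4E,11(13)-trien-12,6-olide, both epimers at the phosphonate α-carbon | `C=C1C(=O)O[C@@H]2/C=C(\C)[C@@H](O[Si](c3ccccc3)(c3ccccc3)C(C)(C)C)C/C=C(/C)[C@@H](OC(C)=O)[C@H](OC(=O)C(C)P(=O)(OCC(F)(F)F)OCC(F)(F)F)[C@@H]12`
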